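## Structural features

The target 31 is the 3-hydroxy-4-methoxybenzoate of a guaiane: a cyclopentane (ring A, C1–C5) and a cycloheptane (ring B, C1, C10, C9, C8, C7, C6, C5) share the C1–C5 bond, and the two ring-fusion hydrogens are trans. Ring A carries a trisubstituted epoxide across C3–C4 with a methyl group on C4; ring B carries a tertiary methyl carbinol at C10, the ester oxygen at C8 and an isopropyl group at C7. The seven stereocentres form two runs, C3–C4–C5–C1–C10 and C7–C8, with C8 and C10 in a 1,3-relationship across ring B. If the face that bears the C8 oxygen is called the upper face, the isopropyl group, H5 and the C4 and C10 methyl groups are also up, whereas H1, the C10 hydroxyl and the epoxide oxygen are down (1R,3R,4S,5S,7R,8R,10R). The fragile groups are the acid-sensitive epoxide, the tertiary alcohol (elimination), the aryl ester (base, hydride) and the electron-rich free phenol (oxidants, acylating agents). The real difficulty is the trans fusion of a five- and a seven-membered ring with no carbonyl beside it for equilibration, together with five substituents on defined faces of a flexible ring B. The key step uses the oxygen on C3: lying between C2 and the methyl-bearing C4 of ring A, it is read as the carbonyl of a cyclopentenone C1=C2–C3(=O)–C4 with a C5=C6 double bond beside it, which is what an allenic Pauson–Khand reaction leaves when C1 and C2 come from an alkyne, C3 from carbon monoxide and C4 and C5 from the outer double bond of an allene. The oxygens on C8 and C10 then sit on opposite faces next to the two new double bonds and can steer hydrogen to C5 and to C1.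

## Logic of the disconnections

31 ⇒ 30 ⇒ 29. Only the aryl O–Si bond separates 31 from 30, and the two epoxide C–O bonds (C3–O, C4–O) are cut back to the C3=C4 alkene of 29. The epoxide is the most acid-sensitive group and is therefore made last but one. This removes two stereocentres; the forward step must deliver oxygen to the lower face, which requires the C10 hydroxyl to be free as a directing group.

29 ⇒ 25 + 28, and 28 ⇒ 26. The acyl C–O bond at C8 is cut to separate the arene from the terpenoid. The gain is convergence. The forward step must acylate the secondary hydroxyl with retention and leave the tertiary one alone; the phenol of 26 is masked as a silyl ether so that it cannot act as a second nucleophile.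

25 ⇒ 23 ⇒ 21 ⇒ 20. The vinylic C3–H bond of 25 is traced to a C3–O bond (enol triflate 23, silyl enol ether 21, ketone 20), because a C3 oxygen is what the carbonylation leaves. The forward sequence must enolise 20 toward C4 and not toward C2.

20 ⇒ 19 ⇒ 17. The C1–H and C5–H bonds are cut one at a time, returning two double bonds (C1=C2, then C5=C6). Each ring-fusion hydrogen is cis to one hydroxyl, so each can be delivered by that hydroxyl. This removes the ring-fusion stereocentres. The forward steps must run in the order C5 then C1, with the C10 oxygen masked during the first, since it is homoallylic to C5=C6 on the wrong face.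

17 ⇒ 15 + 16. The bonds C1–C5, C2–C3 and C3–C4 are cut in one operation. Both rings open to a ten-carbon chain that already carries C7, C8 and C10 in their final configuration. The forward step must engage the outer allene bond and must carbonylate faster than it eliminates.

15 ⇒ 13. The O–Si bond at C10 is cut. The gain is only a protecting group; the forward step must leave the C8 hydroxyl free and the C10 oxygen blocked.

13 ⇒ 12. The C1–C10 bond is cut to a methyl ketone and a two-carbon acetylide. This removes the tertiary stereocentre; the forward addition needs 1,3-induction from the C8 oxygen through a chelate.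

12 ⇒ 11 ⇒ 9 ⇒ 7 + 8. The allene is traced to a propargylic alcohol by restoring the C4–O bond and removing the C6–H bond, and the C4–C5 bond is then cut to a terminal alkyne and 8. The new carbinol centre and the allene axis need no control, because both are erased later.

7 ⇒ 6 ⇒ 3 + 5. The C7–C8 bond is cut. Both chain stereocentres come from one reagent-controlled addition, leaving an achiral aldehyde and a small chiral electrophile. The forward step must transfer the chirality of 3 and give the anti relationship.

3 ⇒ 2 ⇒ 1, and 5 ⇒ 4. The sulfonate is cut to the alcohol, which is resolved from the racemate; the aldehyde comes from the ester by partial reduction. Both 1 and 4 are articles of commerce.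

## Other disconnections considered

Alternative 1: The cut is at C1–C10 and C5–C6, leaving ring A as cyclopent-2-en-1-one A1. A 1-ethoxyvinyl nucleophile, made from ethyl vinyl ether A2, would add to the β-carbon (C1) under a monovalent copper catalyst with a chiral phosphoramidite, and the enolate would be alkylated at C5 by 1-bromo-3-methylbut-2-ene A3 in the same flask to give A4.
- In favour: the electrophile enters anti to the new β-substituent, so the trans relationship at C1/C5 is set at once and under catalyst control. On this point the alternative is the better of the two, since the chosen plan needs two directed hydrogenations (steps 12 and 13) for it.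
- Also in favour: the C4 ketone of A4 has only one enolisable methylene (C3), so the later C3=C4 alkene is easier to place than from 20; here too it is at least the equal.
- Against: no ring is closed. Ring B still lacks C8 and C9 and needs a medium-ring closure, and C7, C8 and C10 would then be set by substrate control on a flexible ring far from C1 and C5.
- Against: an α-alkoxyvinyl group is an uncommon transfer group in catalytic asymmetric conjugate addition, and the metal enolate may exchange protons before it is alkylated.
- Comparison: the chosen plan sets C7, C8 and C10 in an open chain under reagent control and closes both rings in one step, so its weak points lie after the key step; the alternative secures the ring fusion first and has its weak points in everything that follows. Step economy is expected to favour the chosen plan.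

Alternative 2: The cut is at C9–C10 and C8–C9, a one-carbon insertion. Dibromocarbene A6 would add to the trans-fused silyl enol ether A5, and the siloxydibromocyclopropane would open in the same flask to the 2-bromocycloheptenone A7.
- In favour: the trans fusion is carried over from a six-membered ring, where it is easier to secure. The site of insertion is fixed by the enol ether, and C3=C4 is already in place, which is better than the chosen plan on that point. A7 offers the C10 carbonyl for methyl addition.
- Against: A5 itself needs a multistep enantioselective synthesis, so the ring-fusion problem is moved and not removed.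
- Against: the carbene can also attack the trisubstituted C3=C4 alkene that is needed later. From A7 the C8 oxygen has to be introduced at a former alkene carbon cis to the isopropyl group, the bromine removed and the C10 methyl added from the correct face, all by substrate control.
- Comparison: mechanistically the key step is reliable but forms only one ring bond pair and no stereocentre; the chosen key step forms three bonds and two rings. The route is expected to be longer.

Alternative 3: The cut is at C4–C5 and C1–C2 of ring A. A chiral phosphine would add to ethyl buta-2,3-dienoate A8, and the zwitterion would annulate the E-enone A9 to the cyclopentene A10, with the acetyl group and the side chain trans and the alkene at C3=C4.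
- In favour: it is convergent and catalytic, the trans relationship follows from the enone geometry, and the alkene is formed exactly where the epoxide is needed. On alkene placement it is the better plan, and on the C1/C5 relationship at least the equal.
- Against: the annulation can give regioisomers (attack through the α- or the γ-carbon of the zwitterion), and enantiocontrol with simple β-alkyl enones is less dependable. A9 is a skipped dienone that may move into conjugation under the nucleophilic catalyst.
- Against: the ester carbon has to be taken down to the C4 methyl without moving the alkene, and ring B is still open, so C7, C8 and C10 again depend on substrate control during or after a seven-membered ring closure.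
- Comparison: the chosen plan pays for its early chain stereocontrol with a ketone-to-alkene conversion (steps 14–16) that this alternative avoids, but it closes both rings in one step; overall step count should favour the chosen plan.

Key step: step 11

Remarks before the steps:
- Assumption: the allene axis (11–15), the carbinol carbon of 9 and C4 of 17–20 are left uncontrolled and drawn without descriptor, because step 7, step 11 and step 14 erase them.
- Check of configurations: the chain centres of 13 map onto C10, C8 and C7 of 31 without change of spatial arrangement. C7 is S in 13 and 17 and R from 18 on only because C6 loses priority when C5=C6 is saturated.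
- Design of the precursor: the free diol 13 is not cyclised as such. Its tertiary hydroxyl is carried as the triethylsilyl ether 15, because a free C10 hydroxyl is homoallylic to C5=C6 on the lower face and would compete with the C8 hydroxyl in step 12.
- Guaiane numbering is used for all bicyclic compounds. 4 is the ethylene ketal of ethyl acetoacetate.

Step 1
Reactants: 1 (±)-4-methylpent-1-yn-3-ol
Product: 2 (R)-4-methylpent-1-yn-3-ol
Conditions: immobilised Candida antarctica lipase B, vinyl acetate, hexane, 30 °C, stopped just past half conversion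
Reagents that add atoms: none
Why: Lipase-catalysed kinetic resolution by acyl transfer; with ethynyl as the smaller and isopropyl as the larger substituent, the empirical size rule for lipases predicts that the S alcohol is acetylated and the R alcohol is left, and running slightly beyond half conversion should raise its enantiomeric purity.

Step 2
Reactants: 2 (R)-4-methylpent-1-yn-3-ol
Product: 3 (R)-4-methylpent-1-yn-3-yl methanesulfonate
Conditions: MeSO2Cl, Et3N, CH2Cl2, −78 to 0 °C
Reagents that add atoms: methanesulfonyl chloride, CS(=O)(=O)Cl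
Why: O-Sulfonylation of a secondary alcohol; the C–O bond is not touched, so the configuration is retained.

Step 3
Reactants: 4 ethyl 2-(2-methyl-1,3-dioxolan-2-yl)acetate
Product: 5 2-(2-methyl-1,3-dioxolan-2-yl)acetaldehyde
Conditions: i-Bu2AlH, CH2Cl2, −78 °C
Reagents that add atoms: none
Why: Partial reduction of an ester; the tetrahedral aluminium hemiacetal is stable at low temperature and releases the aldehyde only on work-up.

Step 4
Reactants: 3 (R)-4-methylpent-1-yn-3-yl methanesulfonate; 5 2-(2-methyl-1,3-dioxolan-2-yl)acetaldehyde
Product: 6 (2R,3S)-1-(2-methyl-1,3-dioxolan-2-yl)-3-(propan-2-yl)pent-4-yn-2-ol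
Conditions: Pd(OAc)2 (5 mol %), PPh3 (5 mol %), Et2Zn, THF, −20 °C
Reagents that add atoms: none
Why: Zerovalent palladium displaces the mesylate anti in an SN2′ sense, and transmetalation gives a configurationally defined allenylzinc that adds to 5 through a cyclic SE2′ transition state (palladium-catalysed allenylzinc addition of a propargylic mesylate). C7 is formed with net inversion of the mesylate centre, and the aldehyde chain lies away from the isopropyl group, so the C8 hydroxyl is anti to it.

Step 5
Reactants: 6 (2R,3S)-1-(2-methyl-1,3-dioxolan-2-yl)-3-(propan-2-yl)pent-4-yn-2-ol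
Product: 7 triethyl{[(2R,3S)-1-(2-methyl-1,3-dioxolan-2-yl)-3-(propan-2-yl)pent-4-yn-2-yl]oxy}silane
Conditions: Et3SiCl, imidazole, DMF, 0 °C to rt
Reagents that add atoms: chlorotriethylsilane, CC[Si](Cl)(CC)CC
Why: Silylation of the secondary alcohol; the ether keeps the C8 oxygen out of the Mitsunobu activation in step 7 and falls off together with the ketal in step 8.

Step 6
Reactants: 7 triethyl{[(2R,3S)-1-(2-methyl-1,3-dioxolan-2-yl)-3-(propan-2-yl)pent-4-yn-2-yl]oxy}silane; 8 acetaldehyde
Product: 9 (2RS,5S,6R)-7-(2-methyl-1,3-dioxolan-2-yl)-5-(propan-2-yl)-6-(triethylsilyloxy)hept-3-yn-2-ol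
Conditions: n-BuLi, THF, −78 °C; then 8
Reagents that add atoms: none
Why: Addition of a lithium acetylide to an aldehyde; the new carbinol centre is formed as both epimers, which does not matter because it is removed in step 7.

Step 7
Reactants: 9 (2RS,5S,6R)-7-(2-methyl-1,3-dioxolan-2-yl)-5-(propan-2-yl)-6-(triethylsilyloxy)hept-3-yn-2-ol
Product: 11 triethyl{[(2R,3S)-1-(2-methyl-1,3-dioxolan-2-yl)-3-(propan-2-yl)hepta-4,5-dien-2-yl]oxy}silane (both allene epimers), via sulfonylhydrazine adduct 10 (not isolated)
Conditions: PPh3, diethyl azodicarboxylate, THF, −15 °C; 2-nitrobenzenesulfonylhydrazide; then rt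
Reagents that add atoms: none
Why: Mitsunobu displacement of the activated propargylic hydroxyl by the sulfonylhydrazide gives 10, which loses the sulfinic acid on warming; the propargylic diazene transfers hydrogen to C6 with loss of N2 (reductive 1,3-transposition of a propargylic alcohol to an allene). The axis follows the carbinol configuration, so both allene epimers form, and both lead to the same product in step 11 apart from C4.

Step 8
Reactants: 11 triethyl{[(2R,3S)-1-(2-methyl-1,3-dioxolan-2-yl)-3-(propan-2-yl)hepta-4,5-dien-2-yl]oxy}silane
Product: 12 (4R,5S)-4-hydroxy-5-(propan-2-yl)nona-6,7-dien-2-one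
Conditions: 1 M HCl, THF, 0 °C to rt
Reagents that add atoms: water, O
Why: Acid hydrolysis of the dioxolane and of the triethylsilyl ether in one operation; a 1,3-disubstituted allene and a β-hydroxy ketone should tolerate dilute acid at room temperature.

Step 9
Reactants: 12 (4R,5S)-4-hydroxy-5-(propan-2-yl)nona-6,7-dien-2-one
Product: 13 (3R,5R,6S)-3-methyl-6-(propan-2-yl)deca-7,8-dien-1-yne-3,5-diol
Conditions: HC≡CMgBr (3 equiv), THF/CH2Cl2, −78 to −20 °C
Reagents that add atoms: ethynylmagnesium bromide, C#C[Mg]Br
Why: The first equivalent forms a magnesium alkoxide that chelates the ketone in a six-membered half-chair with the C7 chain pseudo-equatorial; the second adds along the axial, chair-forming trajectory (chelation-controlled Grignard addition to a β-hydroxy ketone). The ethynyl group therefore ends anti to the C8 oxygen in the main chain, which is R at C10.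

Step 10
Reactants: 13 (3R,5R,6S)-3-methyl-6-(propan-2-yl)deca-7,8-dien-1-yne-3,5-diol
Product: 15 (3R,5R,6S)-3-methyl-6-(propan-2-yl)-3-(triethylsilyloxy)deca-7,8-dien-1-yn-5-ol, via bis(triethylsilyl) ether 14 (not isolated)
Conditions: Et3SiOTf, 2,6-lutidine, CH2Cl2, −78 to 0 °C; then MeOH, camphorsulfonic acid, −20 °C
Reagents that add atoms: triethylsilyl trifluoromethanesulfonate, CC[Si](CC)(CC)OS(=O)(=O)C(F)(F)F
Why: Exhaustive silylation followed by acid-catalysed methanolysis, which for steric reasons should remove the secondary silyl ether well before the tertiary one (selective desilylation). This leaves the C8 hydroxyl free as the only directing group for step 12.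

Step 11
Reactants: 15 (3R,5R,6S)-3-methyl-6-(propan-2-yl)-3-(triethylsilyloxy)deca-7,8-dien-1-yn-5-ol; 16 carbon monoxide
Product: 17 (7S,8R,10R)-8-hydroxy-10-(triethylsilyloxy)guaia-1,5-dien-3-one (C4 epimers)
Conditions: [Rh(CO)2Cl]2 (5 mol %), CO (1 atm), toluene, 90 °C
Reagents that add atoms: none
Why: Monovalent rhodium binds the alkyne and the outer π bond of the allene and undergoes oxidative cyclometalation to a trivalent rhodacyclopentene, which forms C1–C5 and so closes the seven-membered ring (7-exo-dig with respect to the alkyne, the inner allene bond staying in the ring as C5=C6). Insertion of CO and reductive elimination then form C2–C3 and C3–C4, so the cyclopentenone arises by contraction of the acyl metallacycle and not by a separate cyclisation of the chain. The closest known reaction type is the rhodium-catalysed allenic Pauson–Khand reaction of allenynes with a three-atom tether, which gives bicyclo[5.3.0]decadienones. The first selectivity needed is the outer over the inner allene bond, which is a property of the rhodium catalyst and decides for a seven- and against a six-membered ring. The second is carbonylation over β-hydride loss from the C4 methyl group (cycloisomerisation to a cross-conjugated triene), which the CO atmosphere should secure. The quaternary C10 and the substituents on C7 and C8 favour the folded chain, and the silyl ether removes a free propargylic hydroxyl from the metal. C4 is the only new stereocentre; it is set by syn addition across the allene and follows the allene axis, so 17 forms as both C4 epimers, which is harmless because C4 is enolisable and becomes trigonal in step 14. C7, C8 and C10 are not touched.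

Step 12
Reactants: 17 (7S,8R,10R)-8-hydroxy-10-(triethylsilyloxy)guaia-1,5-dien-3-one (C4 epimers)
Product: 19 (5R,7R,8R,10R)-8,10-dihydroxyguai-1-en-3-one (C4 epimers), via silyl ether 18 (not isolated)
Conditions: [Ir(cod)(PCy3)(py)]PF6 (10 mol %), H2 (1 atm), CH2Cl2, 0 °C to rt; then HF·pyridine, THF, 0 °C to rt
Reagents that add atoms: none
Why: The cationic iridium catalyst binds the C8 hydroxyl and the homoallylic C5=C6 bond and adds H2 from the hydroxyl face (hydroxyl-directed homogeneous hydrogenation), so H5 is placed on the upper face. The silylated C10 oxygen cannot direct, and the C1=C2 enone bond, with a quaternary neighbour and no free hydroxyl in reach, should react more slowly. Fluoride then frees the C10 hydroxyl for step 13.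

Step 13
Reactants: 19 (5R,7R,8R,10R)-8,10-dihydroxyguai-1-en-3-one (C4 epimers)
Product: 20 (1R,5S,7R,8R,10R)-8,10-dihydroxyguaian-3-one (C4 epimers)
Conditions: [Ir(cod)(PCy3)(py)]PF6 (10 mol %), H2 (1 atm), CH2Cl2, rt
Reagents that add atoms: none
Why: The allylic tertiary C10 hydroxyl directs hydrogen to C1=C2 from the lower, concave face, which undirected reagents would avoid (hydroxyl-directed hydrogenation). H1 therefore ends trans to H5; the C8 hydroxyl is three carbons away and should not compete.

Step 14
Reactants: 20 (1R,5S,7R,8R,10R)-8,10-dihydroxyguaian-3-one (C4 epimers)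
Product: 21 (1R,5S,7R,8R,10R)-3,8,10-tris(trimethylsilyloxy)guai-3-ene
Conditions: Me3SiCl, NaI, Et3N, MeCN, rt
Reagents that add atoms: chlorotrimethylsilane, C[Si](C)(C)Cl
Why: Iodotrimethylsilane formed in the flask silylates the ketone reversibly, so the more substituted C3=C4 silyl enol ether should predominate (thermodynamic silyl enol ether formation). Both hydroxyls are silylated at the same time, which protects them in steps 15 and 16, and the C4 centre is erased.

Step 15
Reactants: 21 (1R,5S,7R,8R,10R)-3,8,10-tris(trimethylsilyloxy)guai-3-ene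
Product: 23 (1R,5S,7R,8R,10R)-8,10-bis(trimethylsilyloxy)guai-3-en-3-yl trifluoromethanesulfonate, via lithium enolate 22 (not isolated)
Conditions: MeLi, THF, 0 °C; then PhNTf2, 0 °C to rt
Reagents that add atoms: N-phenylbis(trifluoromethanesulfonimide), O=S(=O)(N(c1ccccc1)S(=O)(=O)C(F)(F)F)C(F)(F)F
Why: Methyllithium cleaves only the enol Si–O bond and, with no proton source present, gives the lithium enolate without loss of regiochemistry; O-sulfonylation by the triflimide gives the enol triflate.

Step 16
Reactants: 23 (1R,5S,7R,8R,10R)-8,10-bis(trimethylsilyloxy)guai-3-en-3-yl trifluoromethanesulfonate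
Product: 25 (1R,5S,7R,8R,10R)-guai-3-ene-8,10-diol, via bis(trimethylsilyl) ether 24 (not isolated)
Conditions: Pd(OAc)2 (5 mol %), PPh3, Bu3N, HCO2H, DMF, 60 °C; then Bu4NF, THF, rt
Reagents that add atoms: none
Why: Oxidative addition of zerovalent palladium to the enol triflate, exchange with formate, loss of CO2 and reductive elimination give the alkene (palladium-catalysed formate reduction of an enol triflate); fluoride then removes both trimethylsilyl ethers.

Step 17
Reactants: 26 3-hydroxy-4-methoxybenzoic acid
Product: 28 3-(tert-butyldimethylsilyloxy)-4-methoxybenzoic acid, via silyl ester 27 (not isolated)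
Conditions: t-BuMe2SiCl, imidazole, DMF, rt; then AcOH, THF, H2O, rt
Reagents that add atoms: tert-butylchlorodimethylsilane, CC(C)(C)[Si](C)(C)Cl
Why: Silylation of both acidic groups followed by selective hydrolysis of the silyl ester, which is far more labile than the aryl silyl ether.

Step 18
Reactants: 25 (1R,5S,7R,8R,10R)-guai-3-ene-8,10-diol; 28 3-(tert-butyldimethylsilyloxy)-4-methoxybenzoic acid
Product: 29 (1R,5S,7R,8R,10R)-10-hydroxyguai-3-en-8-yl 3-(tert-butyldimethylsilyloxy)-4-methoxybenzoate
Conditions: N-ethyl-N′-(3-dimethylaminopropyl)carbodiimide hydrochloride, 4-(dimethylamino)pyridine, CH2Cl2, rt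
Reagents that add atoms: none
Why: Steglich esterification; only the secondary C8 hydroxyl is acylated, the tertiary C10 hydroxyl being too hindered, and the C8–O bond is not broken, so the configuration is retained.

Step 19
Reactants: 29 (1R,5S,7R,8R,10R)-10-hydroxyguai-3-en-8-yl 3-(tert-butyldimethylsilyloxy)-4-methoxybenzoate
Product: 30 (1R,3R,4S,5S,7R,8R,10R)-3,4-epoxy-10-hydroxyguaian-8-yl 3-(tert-butyldimethylsilyloxy)-4-methoxybenzoate
Conditions: VO(acac)2 (10 mol %), t-BuOOH, CH2Cl2, 0 °C to rt
Reagents that add atoms: tert-butyl hydroperoxide, CC(C)(C)OO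
Why: The tertiary C10 hydroxyl binds the vanadium alkylperoxide and delivers oxygen to the alkene face it occupies, the lower face, syn to H1 (hydroxyl-directed vanadium-catalysed epoxidation of a bishomoallylic alcohol). The cis epoxy alcohol cannot open itself, since that would need backside attack.

Step 20
Reactants: 30 (1R,3R,4S,5S,7R,8R,10R)-3,4-epoxy-10-hydroxyguaian-8-yl 3-(tert-butyldimethylsilyloxy)-4-methoxybenzoate
Product: 31 (1R,3R,4S,5S,7R,8R,10R)-3,4-epoxy-10-hydroxyguaian-8-yl 3-hydroxy-4-methoxybenzoate
Conditions: Bu4NF, AcOH, THF, 0 °C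
Reagents that add atoms: none
Why: Fluoride cleaves the aryl silyl ether rapidly; the acetic acid buffer keeps the medium near neutral, so the ester and the epoxide should survive.

## Compound list

1 | (±)-4-methylpent-1-yn-3-ol | CC(C)C(O)C#C | starting material
2 | (R)-4-methylpent-1-yn-3-ol | CC(C)[C@@H](O)C#C | intermediate
3 | (R)-4-methylpent-1-yn-3-yl methanesulfonate | CC(C)[C@@H](OS(C)(=O)=O)C#C | intermediate
4 | ethyl 2-(2-methyl-1,3-dioxolan-2-yl)acetate | CCOC(=O)CC1(C)OCCO1 | starting material
5 | 2-(2-methyl-1,3-dioxolan-2-yl)acetaldehyde | O=CCC1(C)OCCO1 | intermediate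
6 | (2R,3S)-1-(2-methyl-1,3-dioxolan-2-yl)-3-(propan-2-yl)pent-4-yn-2-ol | CC1(OCCO1)C[C@@H](O)[C@H](C#C)C(C)C | intermediate
7 | triethyl{[(2R,3S)-1-(2-methyl-1,3-dioxolan-2-yl)-3-(propan-2-yl)pent-4-yn-2-yl]oxy}silane | CC1(OCCO1)C[C@@H](O[Si](CC)(CC)CC)[C@H](C#C)C(C)C | intermediate
8 | acetaldehyde | CC=O | starting material
9 | (2RS,5S,6R)-7-(2-methyl-1,3-dioxolan-2-yl)-5-(propan-2-yl)-6-(triethylsilyloxy)hept-3-yn-2-ol | CC1(OCCO1)C[C@@H](O[Si](CC)(CC)CC)[C@H](C#CC(C)O)C(C)C | intermediate
10 | N-[(5S,6R)-7-(2-methyl-1,3-dioxolan-2-yl)-5-(propan-2-yl)-6-(triethylsilyloxy)hept-3-yn-2-yl]-2-nitrobenzenesulfonohydrazide, alkylated on the sulfonylated nitrogen | CC1(OCCO1)C[C@@H](O[Si](CC)(CC)CC)[C@H](C#CC(C)N(N)S(=O)(=O)c1ccccc1[N+](=O)[O-])C(C)C | intermediate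
11 | triethyl{[(2R,3S)-1-(2-methyl-1,3-dioxolan-2-yl)-3-(propan-2-yl)hepta-4,5-dien-2-yl]oxy}silane, both allene epimers | CC1(OCCO1)C[C@@H](O[Si](CC)(CC)CC)[C@H](C=C=CC)C(C)C | intermediate
12 | (4R,5S)-4-hydroxy-5-(propan-2-yl)nona-6,7-dien-2-one, both allene epimers | CC(=O)C[C@@H](O)[C@H](C=C=CC)C(C)C | intermediate
13 | (3R,5R,6S)-3-methyl-6-(propan-2-yl)deca-7,8-dien-1-yne-3,5-diol, both allene epimers | C#C[C@](C)(O)C[C@@H](O)[C@H](C=C=CC)C(C)C | intermediate
14 | (3R,5R,6S)-3-methyl-6-(propan-2-yl)-3,5-bis(triethylsilyloxy)deca-7,8-dien-1-yne | C#C[C@](C)(O[Si](CC)(CC)CC)C[C@@H](O[Si](CC)(CC)CC)[C@H](C=C=CC)C(C)C | intermediate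
15 | (3R,5R,6S)-3-methyl-6-(propan-2-yl)-3-(triethylsilyloxy)deca-7,8-dien-1-yn-5-ol, both allene epimers | C#C[C@](C)(O[Si](CC)(CC)CC)C[C@@H](O)[C@H](C=C=CC)C(C)C | intermediate
16 | carbon monoxide | [C-]#[O+] | starting material
17 | (7S,8R,10R)-8-hydroxy-10-(triethylsilyloxy)guaia-1,5-dien-3-one, both C4 epimers | O[C@@H]1C[C@@](C)(O[Si](CC)(CC)CC)C2=CC(=O)C(C)C2=C[C@@H]1C(C)C | intermediate
18 | (5R,7R,8R,10R)-8-hydroxy-10-(triethylsilyloxy)guai-1-en-3-one, both C4 epimers | O[C@@H]1C[C@@](C)(O[Si](CC)(CC)CC)C2=CC(=O)C(C)[C@H]2C[C@@H]1C(C)C | intermediate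
19 | (5R,7R,8R,10R)-8,10-dihydroxyguai-1-en-3-one, both C4 epimers | O[C@@H]1C[C@@](C)(O)C2=CC(=O)C(C)[C@H]2C[C@@H]1C(C)C | intermediate
20 | (1R,5S,7R,8R,10R)-8,10-dihydroxyguaian-3-one, both C4 epimers | O[C@@H]1C[C@@](C)(O)[C@@H]2CC(=O)C(C)[C@H]2C[C@@H]1C(C)C | intermediate
21 | (1R,5S,7R,8R,10R)-3,8,10-tris(trimethylsilyloxy)guai-3-ene | C[Si](C)(C)O[C@@H]1C[C@@](C)(O[Si](C)(C)C)[C@@H]2CC(O[Si](C)(C)C)=C(C)[C@H]2C[C@@H]1C(C)C | intermediate
22 | lithium (1R,5S,7R,8R,10R)-8,10-bis(trimethylsilyloxy)guai-3-en-3-olate | C[Si](C)(C)O[C@@H]1C[C@@](C)(O[Si](C)(C)C)[C@@H]2CC(O[Li])=C(C)[C@H]2C[C@@H]1C(C)C | intermediate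
23 | (1R,5S,7R,8R,10R)-8,10-bis(trimethylsilyloxy)guai-3-en-3-yl trifluoromethanesulfonate | C[Si](C)(C)O[C@@H]1C[C@@](C)(O[Si](C)(C)C)[C@@H]2CC(OS(=O)(=O)C(F)(F)F)=C(C)[C@H]2C[C@@H]1C(C)C | intermediate
24 | (1R,5S,7R,8R,10R)-8,10-bis(trimethylsilyloxy)guai-3-ene | C[Si](C)(C)O[C@@H]1C[C@@](C)(O[Si](C)(C)C)[C@@H]2CC=C(C)[C@H]2C[C@@H]1C(C)C | intermediate
25 | (1R,5S,7R,8R,10R)-guai-3-ene-8,10-diol | O[C@@H]1C[C@@](C)(O)[C@@H]2CC=C(C)[C@H]2C[C@@H]1C(C)C | intermediate
26 | 3-hydroxy-4-methoxybenzoic acid | COc1ccc(C(=O)O)cc1O | starting material
27 | tert-butyldimethylsilyl 3-(tert-butyldimethylsilyloxy)-4-methoxybenzoate | COc1ccc(C(=O)O[Si](C)(C)C(C)(C)C)cc1O[Si](C)(C)C(C)(C)C | intermediate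
28 | 3-(tert-butyldimethylsilyloxy)-4-methoxybenzoic acid | COc1ccc(C(=O)O)cc1O[Si](C)(C)C(C)(C)C | intermediate
29 | (1R,5S,7R,8R,10R)-10-hydroxyguai-3-en-8-yl 3-(tert-butyldimethylsilyloxy)-4-methoxybenzoate | COc1ccc(C(=O)O[C@@H]2C[C@@](C)(O)[C@@H]3CC=C(C)[C@H]3C[C@@H]2C(C)C)cc1O[Si](C)(C)C(C)(C)C | intermediate
30 | (1R,3R,4S,5S,7R,8R,10R)-3,4-epoxy-10-hydroxyguaian-8-yl 3-(tert-butyldimethylsilyloxy)-4-methoxybenzoate | COc1ccc(C(=O)O[C@@H]2C[C@@](C)(O)[C@@H]3C[C@H]4O[C@@]4(C)[C@H]3C[C@@H]2C(C)C)cc1O[Si](C)(C)C(C)(C)C | intermediate
31 | (1R,3R,4S,5S,7R,8R,10R)-3,4-epoxy-10-hydroxyguaian-8-yl 3-hydroxy-4-methoxybenzoate (CNP0264062.2) | COc1ccc(C(=O)O[C@@H]2C[C@@](C)(O)[C@@H]3C[C@H]4O[C@@]4(C)[C@H]3C[C@@H]2C(C)C)cc1O | target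

## Step count and least certain steps

Total step count: 20 steps. Longest linear sequence: 18 steps (1 to 31 through steps 1, 2, 4–16 and 18–20); steps 3 and 17 lie on side branches.

**Step 11 (key step).** The most likely failure is diversion of the rhodacycle into cycloisomerisation (β-hydride loss from the C4 methyl group) or oligomerisation at the unsubstituted alkyne terminus, because CO insertion has to outrun both while a seven-membered ring is formed. The fallback caps the alkyne with silicon, the substrate class for which this cyclisation is best documented, and sets out from 15.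
- Double deprotonation with n-BuLi and treatment with Me3SiCl should give (3R,5R,6S)-3-methyl-6-(propan-2-yl)-3-(triethylsilyloxy)-1-(trimethylsilyl)-5-(trimethylsilyloxy)deca-7,8-dien-1-yne F1.
- Citric acid in methanol should remove the O-silyl group at C8 to give (3R,5R,6S)-3-methyl-6-(propan-2-yl)-3-(triethylsilyloxy)-1-(trimethylsilyl)deca-7,8-dien-1-yn-5-ol F2.
- The same carbonylative cyclisation with [Rh(CO)2Cl]2 under CO should give (7S,8R,10R)-8-hydroxy-10-(triethylsilyloxy)-2-(trimethylsilyl)guaia-1,5-dien-3-one F3.
- Hydroxyl-directed hydrogenation as in step 12 should give (5R,7R,8R,10R)-8-hydroxy-10-(triethylsilyloxy)-2-(trimethylsilyl)guai-1-en-3-one F4.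
- Bu4NF in wet THF should remove both the vinylic silyl group next to the carbonyl and the triethylsilyl ether, so the fallback comes back to the route at 19.

**Step 9.** The most likely failure is loss of 1,3-induction through addition to non-chelated conformers, since THF competes with the ketone for magnesium; this would give the C10 epimer. The fallback uses a neutral bidentate chelate of a β-alkoxy ketone and sets out from 12.
- 4-Methoxybenzyl 2,2,2-trichloroacetimidate with catalytic La(OTf)3 should give (4R,5S)-4-[(4-methoxybenzyl)oxy]-5-(propan-2-yl)nona-6,7-dien-2-one F5.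
- Precomplexation with MgBr2·OEt2 in CH2Cl2 and addition of HC≡CMgBr should give (3R,5R,6S)-5-[(4-methoxybenzyl)oxy]-3-methyl-6-(propan-2-yl)deca-7,8-dien-1-yn-3-ol F6.
- Et3SiOTf and 2,6-lutidine should give (3R,5R,6S)-5-[(4-methoxybenzyl)oxy]-3-methyl-6-(propan-2-yl)-3-(triethylsilyloxy)deca-7,8-dien-1-yne F7.
- Oxidative removal of the benzyl ether with 2,3-dichloro-5,6-dicyano-1,4-benzoquinone brings the fallback back to the route at 15, replacing steps 9 and 10.

**Step 12.** The most likely failure is poor facial selectivity or hydrogen addition across the conjugated system. Hydrogen must be delivered to the face that also carries the allylic isopropyl group, and the alkene is the far end of a dienone. The fallback does not use the C8 hydroxyl at all and sets out from 17.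
- HF·pyridine should give (7S,8R,10R)-8,10-dihydroxyguaia-1,5-dien-3-one F8.
- One equivalent of H2 with [Ir(cod)(PCy3)(py)]PF6, directed by the allylic C10 hydroxyl, should reduce C1=C2 to give (1R,7S,8R,10R)-8,10-dihydroxyguai-5-en-3-one F9. Uptake must be stopped there, because the same hydroxyl could also reach C5=C6.
- 1,8-Diazabicyclo[5.4.0]undec-7-ene should move the remaining double bond into conjugation to give (1R,7R,8R,10R)-8,10-dihydroxyguai-4-en-3-one F10.
- Dissolving-metal reduction (Li, liquid NH3, THF, one equivalent of tert-butanol) should protonate C5 to the more stable trans fusion and leave the C3–C4 lithium enolate, which is trapped with PhNTf2 as (1R,5S,7R,8R,10R)-8,10-dihydroxyguai-3-en-3-yl trifluoromethanesulfonate F11.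
- Formate reduction with Pd(OAc)2 and PPh3 as in step 16 brings the fallback back to the route at 25.

**Step 14.** The most likely failure is incomplete regiocontrol of enolisation, with some silyl enol ether forming toward C2, because the preference for the tetrasubstituted isomer is only thermodynamic. The fallback places the alkene through a halohydrin and sets out from 20.
- Acid-mediated bromination with pyridinium tribromide in acetic acid, which takes place at the more substituted α-carbon, should give (1R,5S,7R,8R,10R)-4-bromo-8,10-dihydroxyguaian-3-one F12.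
- NaBH4 should give (1R,5S,7R,8R,10R)-4-bromoguaiane-3,8,10-triol F13.
- Reductive elimination with Zn in acetic acid, which tolerates either relative configuration, brings the fallback back to the route at 25.

**Step 19.** The most likely failure is weak direction by the remote tertiary hydroxyl, leading to poor facial selectivity or attack from the upper face. The fallback delivers oxygen to the face opposite to that chosen by an undirected electrophile and sets out from 29.
- N-Bromosuccinimide in aqueous THF should form the bromonium ion on the upper face, with water opening it at the tertiary C4 from below, to give (1R,3S,4S,5S,7R,8R,10R)-3-bromo-4,10-dihydroxyguaian-8-yl 3-(tert-butyldimethylsilyloxy)-4-methoxybenzoate F14.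
- K2CO3 in methanol at 0 °C should close the epoxide by displacement of bromide. Since the aryl silyl ether is cleaved under the same conditions, the fallback comes back to the route at 31.

## Further compounds

F1 | step 11 | (3R,5R,6S)-3-methyl-6-(propan-2-yl)-3-(triethylsilyloxy)-1-(trimethylsilyl)-5-(trimethylsilyloxy)deca-7,8-dien-1-yne | C[Si](C)(C)C#C[C@](C)(O[Si](CC)(CC)CC)C[C@@H](O[Si](C)(C)C)[C@H](C=C=CC)C(C)C
F2 | step 11 | (3R,5R,6S)-3-methyl-6-(propan-2-yl)-3-(triethylsilyloxy)-1-(trimethylsilyl)deca-7,8-dien-1-yn-5-ol | C[Si](C)(C)C#C[C@](C)(O[Si](CC)(CC)CC)C[C@@H](O)[C@H](C=C=CC)C(C)C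
F3 | step 11 | (7S,8R,10R)-8-hydroxy-10-(triethylsilyloxy)-2-(trimethylsilyl)guaia-1,5-dien-3-one, both C4 epimers | O[C@@H]1C[C@@](C)(O[Si](CC)(CC)CC)C2=C([Si](C)(C)C)C(=O)C(C)C2=C[C@@H]1C(C)C
F4 | step 11 | (5R,7R,8R,10R)-8-hydroxy-10-(triethylsilyloxy)-2-(trimethylsilyl)guai-1-en-3-one, both C4 epimers | O[C@@H]1C[C@@](C)(O[Si](CC)(CC)CC)C2=C([Si](C)(C)C)C(=O)C(C)[C@H]2C[C@@H]1C(C)C
F5 | step 9 | (4R,5S)-4-[(4-methoxybenzyl)oxy]-5-(propan-2-yl)nona-6,7-dien-2-one | CC(=O)C[C@@H](OCc1ccc(OC)cc1)[C@H](C=C=CC)C(C)C
F6 | step 9 | (3R,5R,6S)-5-[(4-methoxybenzyl)oxy]-3-methyl-6-(propan-2-yl)deca-7,8-dien-1-yn-3-ol | C#C[C@](C)(O)C[C@@H](OCc1ccc(OC)cc1)[C@H](C=C=CC)C(C)C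
F7 | step 9 | (3R,5R,6S)-5-[(4-methoxybenzyl)oxy]-3-methyl-6-(propan-2-yl)-3-(triethylsilyloxy)deca-7,8-dien-1-yne | C#C[C@](C)(O[Si](CC)(CC)CC)C[C@@H](OCc1ccc(OC)cc1)[C@H](C=C=CC)C(C)C
F8 | step 12 | (7S,8R,10R)-8,10-dihydroxyguaia-1,5-dien-3-one, both C4 epimers | O[C@@H]1C[C@@](C)(O)C2=CC(=O)C(C)C2=C[C@@H]1C(C)C
F9 | step 12 | (1R,7S,8R,10R)-8,10-dihydroxyguai-5-en-3-one, both C4 epimers | O[C@@H]1C[C@@](C)(O)[C@@H]2CC(=O)C(C)C2=C[C@@H]1C(C)C
F10 | step 12 | (1R,7R,8R,10R)-8,10-dihydroxyguai-4-en-3-one | O[C@@H]1C[C@@](C)(O)[C@@H]2CC(=O)C(C)=C2C[C@@H]1C(C)C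
F11 | step 12 | (1R,5S,7R,8R,10R)-8,10-dihydroxyguai-3-en-3-yl trifluoromethanesulfonate | O[C@@H]1C[C@@](C)(O)[C@@H]2CC(OS(=O)(=O)C(F)(F)F)=C(C)[C@H]2C[C@@H]1C(C)C
F12 | step 14 | (1R,5S,7R,8R,10R)-4-bromo-8,10-dihydroxyguaian-3-one, C4 unassigned | O[C@@H]1C[C@@](C)(O)[C@@H]2CC(=O)C(C)(Br)[C@H]2C[C@@H]1C(C)C
F13 | step 14 | (1R,5S,7R,8R,10R)-4-bromoguaiane-3,8,10-triol, C3 and C4 unassigned | O[C@@H]1C[C@@](C)(O)[C@@H]2CC(O)C(C)(Br)[C@H]2C[C@@H]1C(C)C
F14 | step 19 | (1R,3S,4S,5S,7R,8R,10R)-3-bromo-4,10-dihydroxyguaian-8-yl 3-(tert-butyldimethylsilyloxy)-4-methoxybenzoate | COc1ccc(C(=O)O[C@@H]2C[C@@](C)(O)[C@@H]3C[C@H](Br)[C@@](C)(O)[C@H]3C[C@@H]2C(C)C)cc1O[Si](C)(C)C(C)(C)C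
A1 | alternative 1 | cyclopent-2-en-1-one | O=C1C=CCC1
A2 | alternative 1 | ethyl vinyl ether | C=COCC
A3 | alternative 1 | 1-bromo-3-methylbut-2-ene | CC(C)=CCBr
A4 | alternative 1 | trans-3-(1-ethoxyvinyl)-2-(3-methylbut-2-enyl)cyclopentanone | O=C1CC[C@@H](C(=C)OCC)[C@@H]1CC=C(C)C
A5 | alternative 2 | trans-4-isopropyl-7-methyl-2-(trimethylsilyloxy)bicyclo[4.3.0]nona-2,7-diene | C[Si](C)(C)OC1=C[C@@H](C(C)C)C[C@@H]2C(C)=CC[C@@H]12
A6 | alternative 2 | dibromocarbene | Br[C]Br
A7 | alternative 2 | trans-fused 9-bromo-7-isopropyl-4-methylbicyclo[5.3.0]deca-3,8-dien-10-one (guaiane numbering) | O=C1C(Br)=C[C@@H](C(C)C)C[C@@H]2C(C)=CC[C@@H]12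
A8 | alternative 3 | ethyl buta-2,3-dienoate | C=C=CC(=O)OCC
A9 | alternative 3 | (E)-7-methyl-6-methylideneoct-3-en-2-one | CC(=O)/C=C/CC(=C)C(C)C
A10 | alternative 3 | ethyl trans-4-acetyl-5-(2-isopropylallyl)cyclopent-1-ene-1-carboxylate | CCOC(=O)C1=CC[C@@H](C(C)=O)[C@@H]1CC(=C)C(C)C
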